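**Retrosynthetic overview**
1. Target 13 ⇒ open-chain (S)-hydroxy-triketo tert-butyl ester 10; rings C and A are both closed from 10 in one flask.
2. Ring C forms first: the C2-OH adds to the C8a ketone and dehydrates to a dihydropyranone. Ring A forms second: thermal acylketene formation, then C4a–C5 closure (6π) and aromatisation. Ring B is purchased.
3. 10 ⇒ C4–C4a Claisen acylation of the trianion of tert-butyl 2-geranyl-3,5-dioxohexanoate 9 with (S)-β-hydroxy ester 4.
4. 4 ⇒ asymmetric hydrogenation of β-keto ester 3 (benzoate 1 + ethyl acetate 2); this sets C2, and its C–O bond is never broken afterwards.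
5. 9 ⇒ tert-butyl acetoacetate 5 + geranyl bromide 6 (geranyl fixed on the future C6), then dianion acetylation with 8.

Assumption: methyl 3-hydroxy-4,5-dimethoxybenzoate (1) is taken as a catalogue chemical; locants C2–C8a below are flavanone numbering.

**Step 1**
Reactants: 1 methyl 3-hydroxy-4,5-dimethoxybenzoate; 2 ethyl acetate
Product: 3 ethyl 3-(3-hydroxy-4,5-dimethoxyphenyl)-3-oxopropanoate
Conditions: LiHMDS (4.0 equiv), THF, −78 °C; 2 (2.0 equiv), then 1; −78 → 0 °C; 1 M HCl
Reagents that add atoms: none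
Why: Crossed Claisen condensation in which the lithium enolate of ethyl acetate acylates on the methyl ester and the product is drained off as its β-keto ester enolate, the phenol riding along as its lithium phenoxide.

**Step 2**
Reactants: 3
Product: 4 ethyl (3S)-3-hydroxy-3-(3-hydroxy-4,5-dimethoxyphenyl)propanoate
Conditions: [RuCl(p-cymene)((R)-SEGPHOS)]Cl (0.5 mol %), H2 (30 bar), EtOH, 60 °C
Reagents that add atoms: none
Why: Noyori asymmetric hydrogenation of a β-keto ester, in which the ester-chelated Ru–(R)-bisphosphine hydride attacks the ketone face that gives the (S)-carbinol for aroylacetates (same facial sense as (R)-3-hydroxybutanoate, descriptor inverted because aryl outranks CH2CO2Et).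

**Step 3**
Reactants: 5 tert-butyl acetoacetate (1.3 equiv); 6 geranyl bromide
Product: 7 tert-butyl 2-geranylacetoacetate [tert-butyl (4E)-2-acetyl-5,9-dimethyldeca-4,8-dienoate, racemic at C2]
Conditions: NaH (1.3 equiv), THF, 0 °C; 6, 0 °C → rt
Reagents that add atoms: none
Why: SN2 C-alkylation of the acetoacetate enolate at the primary allylic carbon keeps the (E)-olefin and places geranyl on the carbon that becomes C6; the racemic α-centre later becomes sp2, so no controlled stereocenter is needed here.

**Step 4**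
Reactants: 7; 8 N-methoxy-N-methylacetamide
Product: 9 tert-butyl 2-[(2E)-3,7-dimethylocta-2,6-dien-1-yl]-3,5-dioxohexanoate
Conditions: LDA (2.2 equiv), THF, −78 → 0 °C; 8 (1.05 equiv), −78 → −20 °C; 1 M HCl, 0 °C
Reagents that add atoms: none
Why: Huckin–Weiler dianion acylation, in which the terminal (γ) carbanion of the β-keto ester dianion adds to the Weinreb amide and the chelated tetrahedral adduct collapses to the 3,5-diketo ester only on work-up.

**Step 5**
Reactants: 9 (2.2 equiv); 4
Product: 10 tert-butyl (9S)-2-[(2E)-3,7-dimethylocta-2,6-dien-1-yl]-9-hydroxy-9-(3-hydroxy-4,5-dimethoxyphenyl)-3,5,7-trioxononanoate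
Conditions: 9, LDA (6.7 equiv), THF, −78 → 0 °C; then 4 pre-treated with LDA (2.0 equiv, THF, −78 °C); −78 → −20 °C; AcOH, −78 °C, pH 6 buffer; used at once
Reagents that add atoms: none
Why: Harris-type polyanion Claisen acylation, in which the trianion of 9 reacts only at its terminal carbanion (future C4a) with the ethyl ester while the carbinol travels as a lithium alkoxide that cannot β-eliminate (as in Claisen condensations of unprotected β-hydroxy esters), so the stereocenter is untouched.

**Step 6**
Reactants: 10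
Product: 13 (2S)-5,7-dihydroxy-2-(3-hydroxy-4,5-dimethoxyphenyl)-6-[(2E)-3,7-dimethylocta-2,6-dien-1-yl]chroman-4-one (CNP0228243.1), via dihydropyranone 11 (not isolated), via acylketene 12 (not isolated)
Conditions: PPTS (10 mol %), 4 Å MS, PhMe (0.01 M), 40 °C, 2 h; then 110 °C, 6 h
Reagents that add atoms: none
Why: Proposed new method: mild acid first closes ring C by hemiketalisation of the C2 hydroxyl onto the C8a ketone and dehydration to the vinylogous ester (the standard δ-hydroxy-β-diketone to 2,3-dihydro-4H-pyran-4-one cyclodehydration, C2–O bond untouched so (S) is retained), which ties up the only oxygen that could otherwise lactonise to a pyrone, and heating then expels tert-butanol from the β-keto tert-butyl ester (the acylketene formation known from tert-butyl acetoacetate transacylations) to give an acylketene whose enol is a dienylketene that closes C4a–C5 by 6π-electrocyclisation and tautomerises to the phenol ring (closest known reactions: the final stage of the Danheiser benzannulation and acylketene-based aromatisations), the geranyl group sitting on the ketene α-carbon so that it can only end up at C6.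

**Compound list**
1 | methyl 3-hydroxy-4,5-dimethoxybenzoate | COC(=O)c1cc(O)c(OC)c(OC)c1 | starting material
2 | ethyl acetate | CCOC(C)=O | starting material
3 | ethyl 3-(3-hydroxy-4,5-dimethoxyphenyl)-3-oxopropanoate | CCOC(=O)CC(=O)c1cc(O)c(OC)c(OC)c1 | intermediate
4 | ethyl (3S)-3-hydroxy-3-(3-hydroxy-4,5-dimethoxyphenyl)propanoate | CCOC(=O)C[C@H](O)c1cc(O)c(OC)c(OC)c1 | intermediate
5 | tert-butyl acetoacetate | CC(=O)CC(=O)OC(C)(C)C | starting material
6 | geranyl bromide [(2E)-1-bromo-3,7-dimethylocta-2,6-diene] | CC(C)=CCC/C(C)=C/CBr | starting material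
7 | tert-butyl 2-geranylacetoacetate (racemic) | CC(=O)C(C/C=C(\C)CCC=C(C)C)C(=O)OC(C)(C)C | intermediate
8 | N-methoxy-N-methylacetamide | CON(C)C(C)=O | starting material
9 | tert-butyl 2-[(2E)-3,7-dimethylocta-2,6-dien-1-yl]-3,5-dioxohexanoate | CC(=O)CC(=O)C(C/C=C(\C)CCC=C(C)C)C(=O)OC(C)(C)C | intermediate
10 | tert-butyl (9S)-2-geranyl-9-hydroxy-9-(3-hydroxy-4,5-dimethoxyphenyl)-3,5,7-trioxononanoate | COc1cc([C@@H](O)CC(=O)CC(=O)CC(=O)C(C/C=C(\C)CCC=C(C)C)C(=O)OC(C)(C)C)cc(O)c1OC | intermediate
11 | tert-butyl 2-geranyl-4-[(2S)-2-(3-hydroxy-4,5-dimethoxyphenyl)-4-oxo-3,4-dihydro-2H-pyran-6-yl]-3-oxobutanoate | COc1cc([C@@H]2CC(=O)C=C(CC(=O)C(C/C=C(\C)CCC=C(C)C)C(=O)OC(C)(C)C)O2)cc(O)c1OC | intermediate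
12 | 2-geranyl-4-[(2S)-2-(3-hydroxy-4,5-dimethoxyphenyl)-4-oxo-3,4-dihydro-2H-pyran-6-yl]but-1-ene-1,3-dione (acylketene) | COc1cc([C@@H]2CC(=O)C=C(CC(=O)C(C/C=C(\C)CCC=C(C)C)=C=O)O2)cc(O)c1OC | intermediate
13 | (2S)-5,7-dihydroxy-2-(3-hydroxy-4,5-dimethoxyphenyl)-6-[(2E)-3,7-dimethylocta-2,6-dien-1-yl]chroman-4-one | COc1cc([C@@H]2CC(=O)c3c(cc(O)c(C/C=C(\C)CCC=C(C)C)c3O)O2)cc(O)c1OC | target

**Step count**
Total steps: 6. Longest linear sequence: 4 steps (1 → 3 → 4 → 10 → 13, or 5 → 7 → 9 → 10 → 13).

**Steps most likely to fail, with fallbacks**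

Step 6 is the riskiest. The acylketene must not form before ring C is closed (otherwise a 4-hydroxy-2-pyrone results). The tert-butyl ester may instead undergo acidolysis and decarboxylation, and prolonged heating could erode the ee or cyclise the geranyl group onto a phenol. The fallback separates the two ring closures and generates the ketene chemically at low temperature. It sets out from 10, which is treated with CSA (5 mol %, CH2Cl2, 0 °C) to give dihydropyranone 11, now isolated. The tert-butyl ester of 11 is cleaved with TMSOTf/2,6-lutidine (CH2Cl2, 0 °C, cold pH 5 work-up) to 2-geranyl-4-[(2S)-2-(3-hydroxy-4,5-dimethoxyphenyl)-4-oxo-3,4-dihydro-2H-pyran-6-yl]-3-oxobutanoic acid F1. This acid is dehydrated with EDC·HCl (CH2Cl2, 0 °C → rt) to acylketene 12, which cyclises as before. The fallback comes back to the route at 13.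

Step 5 is the second risk. The dilithio salt of 4 may be poorly soluble or sluggish, the ester may be enolised instead of acylated, and two equivalents of 9 are consumed. The fallback uses a neutral, protected Weinreb amide and sets out from 4. Silylation (TBSCl, imidazole, DMF) gives ethyl (3S)-3-(tert-butyldimethylsilyloxy)-3-[3-(tert-butyldimethylsilyloxy)-4,5-dimethoxyphenyl]propanoate F2. Amidation (MeNHOMe·HCl, i-PrMgCl, THF, −20 °C) gives (3S)-3-(tert-butyldimethylsilyloxy)-3-[3-(tert-butyldimethylsilyloxy)-4,5-dimethoxyphenyl]-N-methoxy-N-methylpropanamide F3. The trianion of 9 (1.3 equiv, LDA, THF, −78 °C) adds to F3 to give the bis-TBS ether of 10, tert-butyl (9S)-9-(tert-butyldimethylsilyloxy)-9-[3-(tert-butyldimethylsilyloxy)-4,5-dimethoxyphenyl]-2-geranyl-3,5,7-trioxononanoate F4. Buffered desilylation (TBAF/AcOH 1:1, THF, 0 °C → rt) returns the route at 10.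

Step 4 is the third risk. The hindered dianion may deprotonate the enolisable Weinreb acetamide instead of adding to it, returning 7. The fallback replaces acylation by aldol addition and oxidation and sets out from 7. The same dianion (LDA, 2.2 equiv, THF, −78 °C) is added to acetaldehyde to give tert-butyl 2-geranyl-5-hydroxy-3-oxohexanoate F5 as a diastereomer mixture. Oxidation of the β-hydroxy ketone with IBX (EtOAc, 75 °C) returns the route at 9.

**Further compounds**
F1 | step 6 | 2-geranyl-4-[(2S)-2-(3-hydroxy-4,5-dimethoxyphenyl)-4-oxo-3,4-dihydro-2H-pyran-6-yl]-3-oxobutanoic acid | COc1cc([C@@H]2CC(=O)C=C(CC(=O)C(C/C=C(\C)CCC=C(C)C)C(=O)O)O2)cc(O)c1OC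
F2 | step 5 | ethyl (3S)-3-(tert-butyldimethylsilyloxy)-3-[3-(tert-butyldimethylsilyloxy)-4,5-dimethoxyphenyl]propanoate | CCOC(=O)C[C@H](O[Si](C)(C)C(C)(C)C)c1cc(O[Si](C)(C)C(C)(C)C)c(OC)c(OC)c1
F3 | step 5 | (3S)-3-(tert-butyldimethylsilyloxy)-3-[3-(tert-butyldimethylsilyloxy)-4,5-dimethoxyphenyl]-N-methoxy-N-methylpropanamide | CON(C)C(=O)C[C@H](O[Si](C)(C)C(C)(C)C)c1cc(O[Si](C)(C)C(C)(C)C)c(OC)c(OC)c1
F4 | step 5 | tert-butyl (9S)-9-(tert-butyldimethylsilyloxy)-9-[3-(tert-butyldimethylsilyloxy)-4,5-dimethoxyphenyl]-2-geranyl-3,5,7-trioxononanoate | COc1cc([C@@H](O[Si](C)(C)C(C)(C)C)CC(=O)CC(=O)CC(=O)C(C/C=C(\C)CCC=C(C)C)C(=O)OC(C)(C)C)cc(O[Si](C)(C)C(C)(C)C)c1OC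
F5 | step 4 | tert-butyl 2-geranyl-5-hydroxy-3-oxohexanoate | CC(O)CC(=O)C(C/C=C(\C)CCC=C(C)C)C(=O)OC(C)(C)C
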